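**Strategy.** The macrocycle is disconnected at its deoxybenzoin unit, between the methylene carbon next to the ketone and the ring C carbon that carries it (ring C is the meta-phenylene). The key step is a macrocyclising palladium-catalysed ketone α-arylation. It exploits the ketone on ring D (the catechol ring), whose acetyl precursor is the only enolisable site, and forms the CH2–aryl bond, the ketone-flanked methylene and the 18-membered ring in one operation. The precursor is an open-chain, tri-O-methylated acetophenone bearing a single aryl chloride on ring C, meta to the diaryl ether oxygen, assembled convergently by SNAr, Wittig olefination, diimide reduction and Ullmann etherification.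

Key step: step 6

Remarks on the chemistry:
- Ring A is the para-phenylene, ring B the 1,2,3-trisubstituted ring with one hydroxyl, ring C the meta-phenylene, and ring D the catechol ring that carries the ketone.
- The target has no stereocentre. Stilbene 6 is carried on as an E/Z mixture because step 3 removes the double bond.
- Ketone 10 is prepared from the widely stocked ester 8, on the assumption that its own supply is less certain.

Step 1
Reactants: 1 2-fluoro-3-methoxybenzaldehyde; 2 3-chlorophenol
Product: 3 2-(3-chlorophenoxy)-3-methoxybenzaldehyde
Conditions: K2CO3 (1.5 equiv), DMF, 120 °C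
Reagents that add atoms: none
Why: Nucleophilic aromatic substitution (SNAr): the ortho-formyl group stabilises the Meisenheimer adduct at the fluorine-bearing carbon of 1, so the phenoxide of 2 should displace fluoride and set the ring B–O–ring C ether with the chlorine of ring C already in place.

Step 2
Reactants: 3 2-(3-chlorophenoxy)-3-methoxybenzaldehyde; 4 (4-bromobenzyl)triphenylphosphonium bromide
Product: 6 1-bromo-4-{2-[2-(3-chlorophenoxy)-3-methoxyphenyl]ethenyl}benzene (E/Z mixture), via phosphonium ylide 5 (not isolated)
Conditions: 4, KOtBu (1.1 equiv), THF, 0 °C; then 3, 0 °C to rt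
Reagents that add atoms: none
Why: Wittig olefination of the non-enolisable aldehyde 3 with the semi-stabilised benzylic ylide 5 should join rings B and A through a two-carbon unit, and the alkene geometry is irrelevant because step 3 saturates it.

Step 3
Reactants: 6 1-bromo-4-{2-[2-(3-chlorophenoxy)-3-methoxyphenyl]ethenyl}benzene (E/Z mixture)
Product: 7 1-bromo-4-{2-[2-(3-chlorophenoxy)-3-methoxyphenyl]ethyl}benzene
Conditions: p-toluenesulfonyl hydrazide (excess, in portions), NaOAc, DME/H2O, reflux
Reagents that add atoms: none
Why: Diimide reduction: diimide generated by thermolysis of the sulfonyl hydrazide delivers H2 to the C=C bond in a concerted syn transfer and, unlike hydrogenation over palladium on carbon, should leave the C–Br and C–Cl bonds untouched.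

Step 4
Reactants: 8 methyl 3-hydroxy-4,5-dimethoxybenzoate
Product: 10 1-(3-hydroxy-4,5-dimethoxyphenyl)ethanone, via Weinreb amide 9 (not isolated)
Conditions: MeNH(OMe)·HCl (1.5 equiv), MeMgCl (6 equiv), THF, −20 °C to rt; then aq. NH4Cl
Reagents that add atoms: methylmagnesium chloride, C[Mg]Cl
Why: One-pot Weinreb ketone synthesis: the chloromagnesium amide of N,O-dimethylhydroxylamine converts the ester into Weinreb amide 9, whose magnesium chelate after addition of MeMgCl should stop the reaction at the ketone stage, while the phenol is carried along as its magnesium phenoxide.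

Step 5
Reactants: 7 1-bromo-4-{2-[2-(3-chlorophenoxy)-3-methoxyphenyl]ethyl}benzene; 10 1-(3-hydroxy-4,5-dimethoxyphenyl)ethanone
Product: 11 1-[3-(4-{2-[2-(3-chlorophenoxy)-3-methoxyphenyl]ethyl}phenoxy)-4,5-dimethoxyphenyl]ethanone
Conditions: CuI (10 mol%), N,N-dimethylglycine hydrochloride (30 mol%), Cs2CO3 (2 equiv), 1,4-dioxane, 100 °C
Reagents that add atoms: none
Why: Ullmann ether synthesis: monovalent copper ligated by N,N-dimethylglycine should couple the phenoxide of 10 with the C–Br bond of ring A while leaving the less reactive C–Cl bond of ring C in place for the key step.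

Step 6
Reactants: 11 1-[3-(4-{2-[2-(3-chlorophenoxy)-3-methoxyphenyl]ethyl}phenoxy)-4,5-dimethoxyphenyl]ethanone
Product: 12 tri-O-methylmarchantin G (the 18-membered macrocyclic ketone with three methoxy groups)
Conditions: Pd2(dba)3 (5 mol%), XPhos (12 mol%), NaOtBu (2.5 equiv), toluene, 100 °C, syringe-pump addition of 11 over 10 h (final concentration 2 mM)
Reagents that add atoms: none
Why: Zerovalent palladium ligated by XPhos inserts into the only carbon–halogen bond of 11, the C–Cl bond of ring C, NaOtBu converts the acetyl group on ring D into its sodium enolate, and transmetalation followed by C–C reductive elimination from the C-bound arylpalladium enolate forges the CH2–aryl bond. The closest known reaction type is the palladium-catalysed α-arylation of aryl methyl ketones with aryl chlorides, which gives deoxybenzoins by mono-arylation. The single ring closed is the 18-membered macrocycle, formed in the enol-endo sense (both enolate carbons become ring members) by reductive elimination from a 19-membered palladacycle. No stereocentre is created. The step needs ring closure to outrun intermolecular arylation and a second arylation of the product; this should be secured by pseudo-high dilution, by the bulky ligand, by the turns that the ortho-substituted ring B and the two diaryl ether hinges impose on the chain, and by the product resting as its hindered, conjugated enolate. Site selectivity is built into the substrate, since the acetyl CH3 is the only enolisable position and the CH2CH2 bridge is far less acidic.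

Step 7
Reactants: 12 tri-O-methylmarchantin G
Product: 13 marchantin G
Conditions: BBr3 (8 equiv), CH2Cl2, −78 °C to rt; then H2O
Reagents that add atoms: none
Why: Lewis acid-mediated aryl methyl ether cleavage: BBr3 coordinates each methoxy oxygen and bromide removes the methyl group by SN2 attack, whereas the diaryl ether bonds and the ketone should survive, the three phenols being released on hydrolysis.

**Compound list**

1 | 2-fluoro-3-methoxybenzaldehyde | O=Cc1cccc(OC)c1F | starting material
2 | 3-chlorophenol | Oc1cccc(Cl)c1 | starting material
3 | 2-(3-chlorophenoxy)-3-methoxybenzaldehyde | O=Cc1cccc(OC)c1Oc1cccc(Cl)c1 | intermediate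
4 | (4-bromobenzyl)triphenylphosphonium bromide | [Br-].Brc1ccc(C[P+](c2ccccc2)(c2ccccc2)c2ccccc2)cc1 | starting material
5 | (4-bromobenzylidene)triphenylphosphorane (phosphonium ylide, not isolated) | Brc1ccc(C=P(c2ccccc2)(c2ccccc2)c2ccccc2)cc1 | intermediate
6 | 1-bromo-4-{2-[2-(3-chlorophenoxy)-3-methoxyphenyl]ethenyl}benzene (E/Z mixture, geometry not defined) | COc1cccc(C=Cc2ccc(Br)cc2)c1Oc1cccc(Cl)c1 | intermediate
7 | 1-bromo-4-{2-[2-(3-chlorophenoxy)-3-methoxyphenyl]ethyl}benzene | COc1cccc(CCc2ccc(Br)cc2)c1Oc1cccc(Cl)c1 | intermediate
8 | methyl 3-hydroxy-4,5-dimethoxybenzoate | COC(=O)c1cc(O)c(OC)c(OC)c1 | starting material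
9 | 3-hydroxy-N,4,5-trimethoxy-N-methylbenzamide (Weinreb amide, not isolated, present as its magnesium phenoxide) | CON(C)C(=O)c1cc(O)c(OC)c(OC)c1 | intermediate
10 | 1-(3-hydroxy-4,5-dimethoxyphenyl)ethanone | CC(=O)c1cc(O)c(OC)c(OC)c1 | intermediate
11 | 1-[3-(4-{2-[2-(3-chlorophenoxy)-3-methoxyphenyl]ethyl}phenoxy)-4,5-dimethoxyphenyl]ethanone | CC(=O)c1cc(Oc2ccc(CCc3cccc(OC)c3Oc3cccc(Cl)c3)cc2)c(OC)c(OC)c1 | intermediate
12 | tri-O-methylmarchantin G | O=C1Cc2cccc(c2)Oc2c(OC)cccc2CCc2ccc(cc2)Oc2cc1cc(OC)c2OC | intermediate
13 | marchantin G | O=C1Cc2cccc(c2)Oc2c(O)cccc2CCc2ccc(cc2)Oc2cc1cc(O)c2O | target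

**Step count and risks**

Total step count: 7. Longest linear sequence: 6 steps (steps 1, 2, 3, 5, 6 and 7; step 4 is a one-step branch).

Steps most likely to fail:

1. Step 6. Intermolecular arylation could outrun ring closure and give oligomers. Alternatively, slow insertion into the C–Cl bond at millimolar concentration could let the catalyst decay and lead to hydrodechlorination. The fallback closes the same bond with reversed polarity and sets out from 11. Miyaura borylation of the ring C chloride (B2pin2, Pd2(dba)3, XPhos, KOAc, dioxane, 100 °C) should give the pinacol boronate ketone F1. Silylation (TMSOTf, Et3N, CH2Cl2, 0 °C) should give the trimethylsilyl enol ether F2. Bromination with NBS (THF, −78 °C) should give the α-bromo ketone F3. An intramolecular Suzuki–Miyaura coupling of the α-bromo ketone with the arylboronate (Pd(OAc)2, P(o-tolyl)3, K3PO4, THF/H2O, rt, high dilution) should then close the ring; zerovalent palladium inserts into the activated C–Br bond already at room temperature and no strong base is present. The fallback returns to the route at 12.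

2. Step 5. The C–O coupling of the ortho-methoxy-flanked phenol with the unactivated bromide could be sluggish, so that hydrodebromination and base-induced aldol self-condensation of the ketone take over during prolonged heating. The fallback replaces the copper/aryl halide coupling by an oxidative coupling at room temperature and sets out from 7. Bromine–lithium exchange (n-BuLi, THF, −78 °C), quench with B(OiPr)3 and acidic work-up should give the arylboronic acid F4. Chan–Lam coupling of F4 with phenol 10 (Cu(OAc)2, pyridine, 4 Å molecular sieves, CH2Cl2, air, rt) should form the diaryl ether without touching the C–Cl bond. The fallback returns at 11.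

3. Step 3. Diimide could disproportionate faster than it reduces the conjugated, partly trans-configured stilbene, so that the reduction stalls and alkene and bibenzyl become hard to separate. The fallback avoids the stilbene altogether and sets out from 3. Wittig methylenation (methyltriphenylphosphonium bromide, KOtBu, THF) should give the styrene F5. Hydroboration with 9-BBN (THF, rt) should give the B-alkyl-9-BBN adduct F6, which is used without isolation. A B-alkyl Suzuki–Miyaura coupling with 1-bromo-4-iodobenzene (Pd(dppf)Cl2, aq. K3PO4, THF/DMF, rt), selective for the C–I bond, should then build the saturated two-carbon bridge directly. The fallback returns at 7.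

**Further compounds**

F1 | step 6 | 1-{3-[4-(2-{3-methoxy-2-[3-(4,4,5,5-tetramethyl-1,3,2-dioxaborolan-2-yl)phenoxy]phenyl}ethyl)phenoxy]-4,5-dimethoxyphenyl}ethanone | CC(=O)c1cc(Oc2ccc(CCc3cccc(OC)c3Oc3cccc(B4OC(C)(C)C(C)(C)O4)c3)cc2)c(OC)c(OC)c1
F2 | step 6 | trimethylsilyl enol ether of F1 | C=C(O[Si](C)(C)C)c1cc(Oc2ccc(CCc3cccc(OC)c3Oc3cccc(B4OC(C)(C)C(C)(C)O4)c3)cc2)c(OC)c(OC)c1
F3 | step 6 | 2-bromo-1-{3-[4-(2-{3-methoxy-2-[3-(4,4,5,5-tetramethyl-1,3,2-dioxaborolan-2-yl)phenoxy]phenyl}ethyl)phenoxy]-4,5-dimethoxyphenyl}ethanone | BrCC(=O)c1cc(Oc2ccc(CCc3cccc(OC)c3Oc3cccc(B4OC(C)(C)C(C)(C)O4)c3)cc2)c(OC)c(OC)c1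
F4 | step 5 | (4-{2-[2-(3-chlorophenoxy)-3-methoxyphenyl]ethyl}phenyl)boronic acid | OB(O)c1ccc(CCc2cccc(OC)c2Oc2cccc(Cl)c2)cc1
F5 | step 3 | 2-(3-chlorophenoxy)-1-ethenyl-3-methoxybenzene | C=Cc1cccc(OC)c1Oc1cccc(Cl)c1
F6 | step 3 | 9-{2-[2-(3-chlorophenoxy)-3-methoxyphenyl]ethyl}-9-borabicyclo[3.3.1]nonane | COc1cccc(CCB2C3CCCC2CCC3)c1Oc1cccc(Cl)c1
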